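Locants used throughout: C1–C6 are the six stereocentres in the order in which they appear in the target SMILES. Ring A carries a1 (bonded to C1), a2 and a4 (oxygenated) and a6 (bonded to C2). Ring B carries b1 (bonded to C3), b2 and b4 (oxygenated) and b6 (bonded to C4). Ring C carries c1 (bonded to C4), c2 (furan oxygen), c4 (oxygenated) and c6 (bonded to C5).

## Analysis of the target

The target (37, C42H32O9) is a resveratrol trimer with a hexacyclic core. The core consists of an indane (ring A fused to C1, C5, C2), an eight-membered carbocycle (C2, C3, b1, b6, C4, c1, c6, C5) that carries the fused resorcinol rings B and C, and a 2,3-dihydrobenzofuran (c1, c2, O, C6, C4). Three 4-hydroxyphenyl groups sit on C1, C3 and C6. Working through the SMILES gives these relations: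

- H1 and H5 are cis on the cyclopentane, so the aryl group on C1 is cis to ring C on C5.
- H5 and H2 are trans, so the five- and eight-membered rings are trans-fused.
- Ring A on C2 and the aryl group on C3 are trans on the eight-membered ring.
- The C4–C6 bond lies on the face of the eight-membered ring opposite to the aryl group on C3.
- H4 and H6 are trans in the dihydrofuran.
- In these locants the descriptors are 1R, 2R, 3R, 4R, 5S, 6R.

The sensitive groups are the eight free phenols, the doubly benzylic methines and the benzylic C6–O bond of the dihydrofuran, which ionises under acid because it is para to an oxygen substituent. The hard points are the medium ring held between two arenes, the less stable cis relation at C1/C5, and the C3/C4 pair, which is separated by ring B and has no direct stereochemical relay. The strategy rests on one feature: ring C is bonded to C5 and C4 through two adjacent carbons (c6 and c1), with oxygen on c2 next to c1. Ring C can therefore be inserted as 3,5-dimethoxybenzyne into the C4–C5 bond of a six-membered beta-keto ester, the methoxy group next to the aryne fixing the orientation.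

## Retrosynthetic reasoning

**37 from 36 (eight O–CH3 bonds).** The phenols are released last from the octamethyl ether 36. Methyl ethers survive fluoride, organolithium and organocerium reagents, strong acid and hydride without adjustment. The cost is one Lewis-acid deprotection on a molecule that already contains the dihydrofuran.

**36 from 32 and 33 (C4–C6 and O–C6).** Both bonds to C6 are cut together. This keeps the acid-labile dihydrofuran out of every earlier intermediate and turns C4 into the benzhydrol carbon of 32, next to a free phenol on c2, which is a latent ortho-quinone methide (35). The forward step is a [4+1] annulation with the sulfur ylide 34 from salt 33. It must attack C4 on the face of the eight-membered ring opposite to the aryl group on C3 and close the trans-2,3-disubstituted furan. Cutting only O–C6 would need a C6 carbanion adding to the C4 ketone followed by deoxygenation, and hydride would then enter C4 from the open face, which is the face C6 must occupy.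

**32 from 31, 30, and 26 with 27 (C1–H and C1–aryl).** Diol 32 comes from ketone 31 by hydride reduction. C1 is cut twice: the C1–H bond (31 from tertiary alcohol 30) and the C1–aryl bond (30 from indanone 26 and the arylcerium 29 made from 27). Hydrogen is introduced last because the target needs the aryl group on C1 cis to ring C on C5. A nucleophile adds to the C1 cation anti to ring C, so that nucleophile must be hydride and not the arene.

**26 from 24, 23 and 22 (C1–a1).** The five-membered ring is opened at C1–a1, an intramolecular Friedel–Crafts acylation of acid 24. Position a1 is ortho and para to the two methoxy groups of ring A, so this is the electronically matched closure, and it converts the ester carbon of 22 into C1. The methyl ether on c2 is removed before this (22 to 23). It is the only methoxy group ortho to a ketone, and as a phenol it masks the C4 ketone as a chelated phenoxide during the aryl addition to 26.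

**22 from 19 and 8 (C5–c6 and C4–c1 cut, C4–C5 re-formed).** Ring C is excised as aryne 20, which leaves the six-membered beta-keto ester 19. Every other cut of the eight-membered ring (C3–b1, C4–b6, or C5–c6 alone) leads to an end-to-end medium-ring closure. This cut gives the ring by two-carbon expansion of a six-membered ring and delivers all of ring C with the correct oxygen pattern. The forward reaction needs C-arylation at the aryne carbon remote from the methoxy group, capture of the C4 ketone by the aryl anion, and fragmentation.

**19 from 18, and 18 from 13 and 15 (C2–C3 and C4–C5).** The tetralone is cut into the ortho-benzyl benzoate 13 and cinnamate 15, a tandem conjugate addition and Dieckmann condensation. All-trans is the thermodynamic arrangement. The annulation gives racemate 18, which is resolved to 19. A photoenolisation/Diels–Alder assembly of the same two bonds was weighed and kept only as a fallback, for three reasons: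

- Cinnamate esters are poor traps for short-lived photoenols.
- The excited aryl aldehyde would sensitise E/Z isomerisation of the cinnamate.
- No enantioselective variant is established for this dienophile class.

A resolution is accepted so that no unproven asymmetric step precedes the key step.

**13 from 10 and 11; 10 from 9; 15 from 14.** The aryl–benzyl bond is cut (Negishi coupling through 12), then the C–Br bond (bromination of 9), and the ester of 15 is traced to acid 14.

**8 from 6, 2 and 1; 33 from 11.** The C–Si bond comes from directed ortho-metalation of carbamate 2 (through 3, 4 and 5). The triflate comes from phenol 7, released from 6. Sulfonium salt 33 is cut at the C–S bond back to 11.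

## Alternatives that were turned down

**Alternative 1: benzannulation of ring A onto a chiral cyclopentene.**
- Disconnection: ring A is built onto a cyclopentene that already carries C1, C5 and C2.
- Forward key step: irradiation of diazo ketone A2 gives a vinylketene by Wolff rearrangement. [2+2] addition of ethoxyacetylene A3, four-electron ring-opening and six-electron ring closure then give indane A1, with a free phenol on a2 and an ethyl ether on a4.
- For: the three indane stereocentres, including the awkward cis C1/C5 pair, are set on a small ring before the arene exists. The resorcinol oxygens arrive regiospecifically, and no acid touches the skeleton.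
- Against: A1 answers only the indane. C3 is still a protected hydroxymethyl group, so C3, ring B, C4, ring C and the furan all remain, and the eight-membered ring would have to be closed end to end. The chiral cyclopentene needs its own multistep asymmetric synthesis, and the differentiated ethyl ether is of no use for this target.
- Comparison: it is stronger than the chosen route on C1, which there depends on a late hydride delivery. The chosen route instead forms the medium ring and all of ring C in one step from a six-membered ring, in far fewer operations.

**Alternative 2: ring contraction of a dihydronaphthalene with trivalent iodine.**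
- Disconnection: the indane is traced to the cis-1,2-diaryl-1,2-dihydronaphthalene A5.
- Forward key step: a hydroxy(tosyloxy)iodoarene in methanol adds to the C2=C3 alkene, ring A shifts from C3 to C2, and C3 is left as the dimethyl acetal in A4.
- For: the 1,2-shift is stereospecific and gives the 1,2-cis-2,3-trans indane with C3 at the aldehyde level, ready for aryl addition. On the five-membered ring it is at least as well controlled as the chosen route.
- Against: the electron-rich dimethoxyarenes and the doubly benzylic C–H bonds of A5 are exposed to an oxidant that can also aromatise the dihydronaphthalene. A5 itself must be made enantiopure. After the contraction the same unsolved problem remains as in alternative 1: C3 to ring B to C4 to ring C by direct medium-ring closure.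
- Comparison: equal or better for the indane, weaker for everything else. The chosen route uses the indane closure (step 12) only as a simple acylation after the eight-membered ring already exists.

**Alternative 3: closure of the eight-membered ring by palladium enolate arylation at C5.**
- Disconnection: the C5–c6 bond is made last.
- Forward key step: the indanone enolate of A7 is coupled with the aryl bromide on ring C by a palladium catalyst with a bulky phosphine and an alkoxide base, giving hexacyclic ketone A6.
- For: it is convergent, the end-game after A6 is very short (aryl addition, ionic hydrogenation, deprotection), and C5 is set alpha to a ketone under thermodynamic control, the same control element the chosen route uses. On the number of steps after the medium ring it is the stronger plan.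
- Against: the ring is closed end to end through a nine-membered palladacycle at a hindered secondary enolate carbon, where reductive elimination competes with dehalogenation and intermolecular coupling. The dihydrofuran must survive hot alkoxide. A7 must already contain C2, C3, C4 and C6, with the C3/C4 relation across ring B set without the help of the ring.
- Comparison: the chosen route makes the medium ring by expansion, with no entropic penalty, and uses the finished rigid ring to direct C4 and C6.

Key step: step 9

Assumption: the fraction collected in step 8 is identified once as the (2R,3S,4R) enantiomer 19 by crystallography of a heavy-atom derivative or by ECD; the elution order is not predicted.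

## Route

Step 1
Reactants: 1 3,5-dimethoxyphenol
Product: 2 3,5-dimethoxyphenyl N-isopropylcarbamate
Conditions: i-PrNCO, Et3N (cat.), CH2Cl2, 25 °C
Reagents that add atoms: isopropyl isocyanate, CC(C)N=C=O
Why: Base-catalysed addition of the phenol to the isocyanate (carbamoylation) installs the directing group for ortho-silylation, which can later be removed under mild base.

Step 2
Reactants: 2 3,5-dimethoxyphenyl N-isopropylcarbamate
Product: 6 3,5-dimethoxy-2-(trimethylsilyl)phenyl N-isopropylcarbamate, via N-silyl carbamate 3 (not isolated), via aryllithium 4 (not isolated), via bis-silyl carbamate 5 (not isolated)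
Conditions: TMSOTf, TMEDA, Et2O, 0 °C; n-BuLi, TMEDA, −78 °C; TMSCl, −78 to 25 °C; aq. NaHSO4
Reagents that add atoms: chlorotrimethylsilane, C[Si](C)(C)Cl
Why: Directed ortho-metalation: after N-silylation in situ the carbamate directs lithiation to the carbon flanked by the carbamate and a methoxy group, the aryllithium is silylated, and the N–Si bond is lost on aqueous work-up.

Step 3
Reactants: 6 3,5-dimethoxy-2-(trimethylsilyl)phenyl N-isopropylcarbamate
Product: 8 3,5-dimethoxy-2-(trimethylsilyl)phenyl trifluoromethanesulfonate, via silyl phenol 7 (not isolated)
Conditions: Et2NH, DBU, MeCN, 40 °C; then PhNTf2, 25 °C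
Reagents that add atoms: N-phenylbis(trifluoromethanesulfonimide), O=S(=O)(N(c1ccccc1)S(=O)(=O)C(F)(F)F)C(F)(F)F
Why: E1cB cleavage of the N–H carbamate (the isocyanate released is scavenged by diethylamine) unmasks the phenoxide, which is triflated in the same flask to give the ortho-silyl aryl triflate, the standard fluoride-triggered aryne precursor.

Step 4
Reactants: 9 methyl 3,5-dimethoxybenzoate
Product: 10 methyl 2-bromo-3,5-dimethoxybenzoate
Conditions: NBS, MeCN, 0 to 25 °C
Reagents that add atoms: N-bromosuccinimide, O=C1CCC(=O)N1Br
Why: Electrophilic aromatic bromination; the position ortho to the ester is activated ortho and para by the two methoxy groups and is less hindered than the position between them.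

Step 5
Reactants: 10 methyl 2-bromo-3,5-dimethoxybenzoate; 11 4-methoxybenzyl chloride
Product: 13 methyl 3,5-dimethoxy-2-(4-methoxybenzyl)benzoate, via benzylzinc chloride 12 (not isolated)
Conditions: 11, Zn, LiCl, THF, 25 °C; then 10, Pd(OAc)2 (2 mol %), SPhos (4 mol %), THF, 50 °C
Reagents that add atoms: none
Why: Zinc insertion into the benzylic chloride followed by Negishi coupling; the biarylphosphine is chosen for the di-ortho-substituted bromide and the organozinc tolerates the ester.

Step 6
Reactants: 14 (E)-3,5-dimethoxycinnamic acid
Product: 15 methyl (E)-3,5-dimethoxycinnamate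
Conditions: MeOH, H2SO4 (cat.), reflux
Reagents that add atoms: methanol, CO
Why: Fischer esterification; the E alkene is not affected.

Step 7
Reactants: 13 methyl 3,5-dimethoxy-2-(4-methoxybenzyl)benzoate; 15 methyl (E)-3,5-dimethoxycinnamate
Product: 18 racemic all-trans methyl 3-(3,5-dimethoxyphenyl)-5,7-dimethoxy-4-(4-methoxyphenyl)-1-oxo-1,2,3,4-tetrahydronaphthalene-2-carboxylate, via benzylic lithium species 16 (not isolated), via Michael adduct enolate 17 (not isolated)
Conditions: lithium diisopropylamide, THF, −78 °C; then 15, −78 to 0 °C; aq. NH4Cl
Reagents that add atoms: none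
Why: Tandem Michael addition and Dieckmann condensation (Staunton–Weinreb annulation): lateral lithiation gives the extended ester enolate 16, whose benzylic carbon (C3) adds to the beta-carbon (C2) of 15, and ester enolate 17 closes onto the aryl ester (C4–C5). C2 and C3 are set together and should carry the two aryl groups trans (both pseudo-equatorial in the chair-like closure), while C5 equilibrates through the enol to the all-trans isomer; the product is racemic.

Step 8
Reactants: 18 racemic all-trans tetralone beta-keto ester
Product: 19 methyl (2R,3S,4R)-3-(3,5-dimethoxyphenyl)-5,7-dimethoxy-4-(4-methoxyphenyl)-1-oxo-1,2,3,4-tetrahydronaphthalene-2-carboxylate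
Conditions: preparative SFC, amylose tris(3,5-dimethylphenylcarbamate) stationary phase, CO2/MeOH
Reagents that add atoms: none
Why: Resolution by chromatography on a chiral stationary phase; the enantiomers differ in the configurationally fixed C2/C3 pair, so keto–enol exchange at C5 does not interconvert them.

Step 9
Reactants: 19 (2R,3S,4R)-tetralone beta-keto ester; 8 3,5-dimethoxy-2-(trimethylsilyl)phenyl trifluoromethanesulfonate
Product: 22 dibenzocyclooctenone keto ester (C4 ketone between rings B and C; methyl ester on C5; ring A on C2; 4-methoxyphenyl on C3; H2/H3 trans; H2/H5 trans), via 3,5-dimethoxybenzyne 20 (not isolated), via benzocyclobutenoxide 21 (not isolated)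
Conditions: CsF (2.5 equiv), MeCN, 80 °C
Reagents that add atoms: none
Why: Fluoride attacks silicon of 8 and triflate leaves to give 3,5-dimethoxybenzyne 20, while CsF also converts the acidic beta-keto ester 19 into its caesium enolate. The enolate carbon C5 adds to the aryne carbon remote from the methoxy group (c6), because the charge then develops at c1 next to the inductively withdrawing C–O bond, and this places the ketone next to the future furan oxygen as ring C requires. The aryl anion at c1 adds to the C4 ketone in a 4-exo-trig closure to the cis-fused benzocyclobutenoxide 21, which opens by retro-aldol cleavage of the old C4–C5 bond to the diaryl ketone and an ester enolate. The eight-membered ring therefore arises by two-carbon ring expansion of the six-membered ring (C5–c6 and C4–c1 formed, C4–C5 lost) and not by end-to-end cyclisation. The closest known reaction is the acyl-alkylation of arynes with cyclic beta-keto esters, which is also established with 3,5-dioxygenated benzynes. C2 and C3 are untouched; C5 is re-formed by protonation of the ester enolate and, being alpha to the ester and benzylic, should equilibrate under the basic conditions to the epimer with the ester trans to ring A on C2 (and it is corrected again alpha to the ketone in step 12). The step needs C- over O-arylation and ketone capture over simple protonation of the aryl anion; the soft enolate carbon and the ketone held close to the carbanion favour both, but the aryl-bearing C2 next to the reacting carbon makes this a demanding member of the substrate class. Racemisation by retro-Michael opening of the enolate is not expected, because the benzylic carbanion released would be far less stabilised than the beta-keto ester enolate.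

Step 10
Reactants: 22 dibenzocyclooctenone keto ester
Product: 23 phenol keto ester (as 22 with OH in place of OCH3 on c2)
Conditions: BCl3, CH2Cl2, −78 to 0 °C
Reagents that add atoms: none
Why: Chelation-controlled ether cleavage: BCl3 binds the C4 carbonyl and cleaves only the methoxy group ortho to it (c2). The hydrogen-bonded phenol is the later furan oxygen and shields the C4 ketone in step 13.

Step 11
Reactants: 23 phenol keto ester
Product: 24 phenol keto acid (CO2H on C5)
Conditions: LiOH, THF/MeOH/H2O, 50 °C; then aq. HCl
Reagents that add atoms: lithium hydroxide, [Li+].[OH-]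
Why: Saponification of the methyl ester; any epimerisation at C5 under base leads to the same thermodynamic epimer.

Step 12
Reactants: 24 phenol keto acid
Product: 26 indanone (C1 ketone bonded to a1; C4 ketone; c2 phenol; H2/H5 trans), via mixed trifluoroacetic anhydride 25 (not isolated)
Conditions: (CF3CO)2O, CH2Cl2, 0 to 25 °C; then K2CO3, MeOH, 25 °C
Reagents that add atoms: none
Why: Intramolecular Friedel–Crafts acylation through the mixed anhydride: the acyl group attacks ring A at a1, ortho and para to its methoxy groups, and closes the five-membered ring, whereas six- or seven-membered closures onto the other rings would need unactivated positions. C5 is now alpha to the C1 ketone, and the mild base of the work-up should settle the trans ring fusion expected for a 2,3-disubstituted indanone and cleave any aryl trifluoroacetate.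

Step 13
Reactants: 26 indanone; 27 4-bromoanisole
Product: 30 tertiary alcohol (4-methoxyphenyl and OH on C1; aryl expected trans to ring C on C5), via 4-methoxyphenyllithium 28 (not isolated), via 4-methoxyphenylcerium dichloride 29 (not isolated)
Conditions: 27, n-BuLi, THF, −78 °C; CeCl3, −78 °C; then 26, −78 to −40 °C
Reagents that add atoms: none
Why: 1,2-Addition of an organocerium reagent, which suppresses enolisation of the 2-aryl-indanone. The first equivalent deprotonates the phenol, and the chelated phenoxide deactivates the hindered C4 diaryl ketone, so only C1 is attacked. The carbinol configuration does not matter because C1 becomes planar in step 14.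

Step 14
Reactants: 30 tertiary alcohol
Product: 31 ketone with C1 set (H1 cis to H5; C4 ketone; c2 phenol)
Conditions: Et3SiH, CF3CO2H, CH2Cl2, −40 to 0 °C
Reagents that add atoms: none
Why: Ionic hydrogenation: the tertiary, doubly benzylic alcohol ionises at low temperature and the silane reduces the cation from the face opposite to ring C on C5, leaving the 4-methoxyphenyl group cis to ring C as in the target. The hydrogen-bonded diaryl ketone is not reduced under these mild conditions.

Step 15
Reactants: 31 ketone
Product: 32 ortho-hydroxybenzhydrol (C4 carbinol as a mixture of epimers; c2 phenol)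
Conditions: NaBH4, THF/MeOH, 0 to 25 °C
Reagents that add atoms: none
Why: Hydride reduction of the ortho-hydroxy diaryl ketone gives the precursor of the ortho-quinone methide; the carbinol configuration is lost in the next step.

Step 16
Reactants: 11 4-methoxybenzyl chloride
Product: 33 1-(4-methoxybenzyl)tetrahydrothiophenium tetrafluoroborate
Conditions: tetrahydrothiophene, NaBF4, MeCN, 25 °C
Reagents that add atoms: tetrahydrothiophene, C1CCSC1; sodium tetrafluoroborate, [Na+].F[B-](F)(F)F
Why: S-Alkylation of the sulfide by the reactive benzylic chloride with exchange to a non-nucleophilic counter-ion; the salt is used freshly as the source of the semi-stabilised ylide.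

Step 17
Reactants: 32 ortho-hydroxybenzhydrol; 33 1-(4-methoxybenzyl)tetrahydrothiophenium tetrafluoroborate
Product: 36 octamethyl ether of the target, via sulfonium ylide 34 (not isolated), via ortho-quinone methide 35 (not isolated)
Conditions: 33, Cs2CO3, MeCN, 25 to 50 °C
Reagents that add atoms: none
Why: Formal [4+1] annulation of an ortho-quinone methide with a sulfur ylide: base releases ylide 34 and, by 1,4-elimination of water from the phenoxide, quinone methide 35; conjugate addition of the ylide to C4 and 5-exo-tet displacement of the sulfide by the phenoxide close the dihydrofuran. C4 is set by attack on the face of the eight-membered ring opposite to the aryl group on C3 and to C1 on C5, and C6 by the preference of this annulation for the trans-2,3-disubstituted product.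

Step 18
Reactants: 36 octamethyl ether of the target
Product: 37 target
Conditions: BBr3, CH2Cl2, −78 to 25 °C; then MeOH/H2O
Reagents that add atoms: none
Why: Exhaustive Lewis-acid cleavage of the eight aryl methyl ethers; if the benzylic C6–O bond ionises reversibly, the trans-dihydrofuran is the favoured isomer on reclosure.

## Compound list

1 | 3,5-dimethoxyphenol | COc1cc(O)cc(OC)c1 | starting material
2 | 3,5-dimethoxyphenyl N-isopropylcarbamate | COc1cc(OC)cc(OC(=O)NC(C)C)c1 | intermediate
3 | 3,5-dimethoxyphenyl N-isopropyl-N-(trimethylsilyl)carbamate | COc1cc(OC)cc(OC(=O)N(C(C)C)[Si](C)(C)C)c1 | intermediate (not isolated)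
4 | 2-lithio-3,5-dimethoxyphenyl N-isopropyl-N-(trimethylsilyl)carbamate | COc1cc(OC)c([Li])c(OC(=O)N(C(C)C)[Si](C)(C)C)c1 | intermediate (not isolated)
5 | 3,5-dimethoxy-2-(trimethylsilyl)phenyl N-isopropyl-N-(trimethylsilyl)carbamate | COc1cc(OC)c([Si](C)(C)C)c(OC(=O)N(C(C)C)[Si](C)(C)C)c1 | intermediate (not isolated)
6 | 3,5-dimethoxy-2-(trimethylsilyl)phenyl N-isopropylcarbamate | COc1cc(OC)c([Si](C)(C)C)c(OC(=O)NC(C)C)c1 | intermediate
7 | 3,5-dimethoxy-2-(trimethylsilyl)phenol (as its amidinium salt) | COc1cc(OC)c([Si](C)(C)C)c(O)c1 | intermediate (not isolated)
8 | 3,5-dimethoxy-2-(trimethylsilyl)phenyl trifluoromethanesulfonate | COc1cc(OC)c([Si](C)(C)C)c(OS(=O)(=O)C(F)(F)F)c1 | intermediate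
9 | methyl 3,5-dimethoxybenzoate | COC(=O)c1cc(OC)cc(OC)c1 | starting material
10 | methyl 2-bromo-3,5-dimethoxybenzoate | COC(=O)c1cc(OC)cc(OC)c1Br | intermediate
11 | 4-methoxybenzyl chloride | COc1ccc(CCl)cc1 | starting material
12 | (4-methoxybenzyl)zinc chloride | COc1ccc(C[Zn]Cl)cc1 | intermediate (not isolated)
13 | methyl 3,5-dimethoxy-2-(4-methoxybenzyl)benzoate | COC(=O)c1cc(OC)cc(OC)c1Cc1ccc(OC)cc1 | intermediate
14 | (E)-3,5-dimethoxycinnamic acid | COc1cc(/C=C/C(=O)O)cc(OC)c1 | starting material
15 | methyl (E)-3,5-dimethoxycinnamate | COc1cc(/C=C/C(=O)OC)cc(OC)c1 | intermediate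
16 | benzylic lithium derivative of 13 (extended ester enolate) | COC(=O)c1cc(OC)cc(OC)c1C([Li])c1ccc(OC)cc1 | intermediate (not isolated)
17 | lithium ester enolate of the Michael adduct (racemic; aryl groups on C2 and C3 in the relative sense of 18; one enantiomer drawn) | COc1cc(OC)cc(c1)[C@H](C=C(OC)O[Li])[C@H](c1ccc(OC)cc1)c1c(OC)cc(OC)cc1C(=O)OC | intermediate (not isolated)
18 | racemic all-trans methyl 3-(3,5-dimethoxyphenyl)-5,7-dimethoxy-4-(4-methoxyphenyl)-1-oxo-1,2,3,4-tetrahydronaphthalene-2-carboxylate (racemate; one enantiomer drawn) | COc1cc(OC)cc(c1)[C@H]1[C@H](c2ccc(OC)cc2)c2c(OC)cc(OC)cc2C(=O)[C@@H]1C(=O)OC | intermediate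
19 | methyl (2R,3S,4R)-3-(3,5-dimethoxyphenyl)-5,7-dimethoxy-4-(4-methoxyphenyl)-1-oxo-1,2,3,4-tetrahydronaphthalene-2-carboxylate | COc1cc(OC)cc(c1)[C@H]1[C@H](c2ccc(OC)cc2)c2c(OC)cc(OC)cc2C(=O)[C@@H]1C(=O)OC | intermediate
20 | 3,5-dimethoxybenzyne (1,2-didehydro-3,5-dimethoxybenzene) | COC1=CC(OC)=CC#C1 | intermediate (not isolated)
21 | caesium benzocyclobutenoxide (cis-fused four-membered ring C4, C5, c6, c1; ring C on the face of the tetralin opposite to ring A) | COc1cc(OC)cc(c1)[C@H]1[C@H](c2ccc(OC)cc2)c2c(OC)cc(OC)cc2[C@]3([O-])c4c(OC)cc(OC)cc4[C@]13C(=O)OC.[Cs+] | intermediate (not isolated)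
22 | dibenzocyclooctenone keto ester (C4 ketone; CO2CH3 on C5; ring A on C2; 4-methoxyphenyl on C3; H2/H3 trans; H2/H5 trans) | COC(=O)[C@H]1c2cc(OC)cc(OC)c2C(=O)c2cc(OC)cc(OC)c2[C@@H](c2ccc(OC)cc2)[C@@H]1c1cc(OC)cc(OC)c1 | intermediate
23 | phenol keto ester (22 with OH on c2) | COC(=O)[C@H]1c2cc(OC)cc(O)c2C(=O)c2cc(OC)cc(OC)c2[C@@H](c2ccc(OC)cc2)[C@@H]1c1cc(OC)cc(OC)c1 | intermediate
24 | phenol keto acid (23 with CO2H on C5) | OC(=O)[C@H]1c2cc(OC)cc(O)c2C(=O)c2cc(OC)cc(OC)c2[C@@H](c2ccc(OC)cc2)[C@@H]1c1cc(OC)cc(OC)c1 | intermediate
25 | mixed anhydride of 24 with trifluoroacetic acid | O=C(OC(=O)C(F)(F)F)[C@H]1c2cc(OC)cc(O)c2C(=O)c2cc(OC)cc(OC)c2[C@@H](c2ccc(OC)cc2)[C@@H]1c1cc(OC)cc(OC)c1 | intermediate (not isolated)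
26 | indanone (C1 ketone on a1; C4 ketone; c2 phenol; trans-fused five- and eight-membered rings) | O=C2c3c(OC)cc(OC)cc3[C@H]3[C@H](c4ccc(OC)cc4)c4c(OC)cc(OC)cc4C(=O)c4c(O)cc(OC)cc4[C@H]23 | intermediate
27 | 4-bromoanisole | COc1ccc(Br)cc1 | starting material
28 | 4-methoxyphenyllithium | COc1ccc([Li])cc1 | intermediate (not isolated)
29 | (4-methoxyphenyl)cerium dichloride | COc1ccc([Ce](Cl)Cl)cc1 | intermediate (not isolated)
30 | tertiary alcohol (OH on C1 cis to ring C on C5; 4-methoxyphenyl trans to ring C) | COc1ccc([C@@]2(O)c3c(OC)cc(OC)cc3[C@H]3[C@H](c4ccc(OC)cc4)c4c(OC)cc(OC)cc4C(=O)c4c(O)cc(OC)cc4[C@H]23)cc1 | intermediate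
31 | ketone with C1 set (4-methoxyphenyl on C1 cis to ring C on C5; C4 ketone; c2 phenol) | COc1ccc([C@@H]2c3c(OC)cc(OC)cc3[C@H]3[C@H](c4ccc(OC)cc4)c4c(OC)cc(OC)cc4C(=O)c4c(O)cc(OC)cc4[C@H]23)cc1 | intermediate
32 | ortho-hydroxybenzhydrol (C4 carbinol, both epimers; c2 phenol) | COc1ccc([C@@H]2c3c(OC)cc(OC)cc3[C@H]3[C@H](c4ccc(OC)cc4)c4c(OC)cc(OC)cc4C(O)c4c(O)cc(OC)cc4[C@H]23)cc1 | intermediate
33 | 1-(4-methoxybenzyl)tetrahydrothiophenium tetrafluoroborate | COc1ccc(C[S+]2CCCC2)cc1.F[B-](F)(F)F | intermediate
34 | 1-(4-methoxybenzylidene)tetrahydrothiophenium ylide | COc1ccc([CH-][S+]2CCCC2)cc1 | intermediate (not isolated)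
35 | ortho-quinone methide (C4=c1 within the eight-membered ring, ring-cis; c2 carbonyl) | COc1ccc([C@@H]2c3c(OC)cc(OC)cc3[C@H]3[C@H](c4ccc(OC)cc4)c4c(OC)cc(OC)cc4C=C4C(=O)C=C(OC)C=C4[C@H]23)cc1 | intermediate (not isolated)
36 | octamethyl ether of the target (configuration as 37) | COc1ccc([C@@H]2c3c(OC)cc(OC)cc3[C@H]3[C@H](c4ccc(OC)cc4)c4c(OC)cc(OC)cc4[C@@H]4c5c(cc(OC)cc5[C@H]23)O[C@H]4c2ccc(OC)cc2)cc1 | intermediate
37 | target | Oc1ccc([C@@H]2c3c(O)cc(O)cc3[C@H]3[C@H](c4ccc(O)cc4)c4c(O)cc(O)cc4[C@@H]4c5c(cc(O)cc5[C@H]23)O[C@H]4c2ccc(O)cc2)cc1 | target

## Step count and least certain steps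

Total: 18 steps. Longest linear sequence: 13 steps (4, 5, 7 to 15, 17, 18, from methyl 3,5-dimethoxybenzoate 9).

**Step 9 (key step).** The most likely failure is arylation of C5 without capture of the ketone (the aryl anion is protonated), or O-arylation, because C5 sits next to the aryl-bearing C2 and the enolate is hindered. A second concern is slow loss of enantiopurity by retro-Michael opening at 80 °C, and a C5 epimer that is cis to ring A, which would have to be corrected alpha to the ketone after step 12. The fallback is the stepwise anionic counterpart and runs from 19 to 22. 1,2-Dibromo-3,5-dimethoxybenzene F1 (bromination of 1-bromo-3,5-dimethoxybenzene) is coupled at its less hindered bromide with the enolate of 19 (Pd(OAc)2, a bulky biarylphosphine, K3PO4) to give the alpha-(2-bromo-3,5-dimethoxyphenyl) keto ester F2. Bromine–lithium exchange on F2 (t-BuLi, THF, −100 °C) then generates the same aryl anion next to the methoxy group, which adds to the C4 ketone and fragments to the ester enolate, giving 22 after protonation.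

**Step 7.** The lithiated ester 16 may condense with unreacted 13, and the conjugate addition may not be fully trans-selective for C2/C3, since the selectivity depends on a closure that is not under thermodynamic control at C3. The fallback builds the same two bonds by cycloaddition and runs from 13 to 18. Reduction of 13 (LiAlH4) gives [3,5-dimethoxy-2-(4-methoxybenzyl)phenyl]methanol F3, and oxidation (MnO2) gives 3,5-dimethoxy-2-(4-methoxybenzyl)benzaldehyde F4. Irradiation of F4 (350 nm, degassed toluene) with an excess of 15 gives, by photoenolisation and endo Diels–Alder addition, the racemic tetralol F5 (OH cis to the ester). Oxidation with Dess–Martin periodinane returns to 18, which is resolved as before.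

**Step 14.** The C1 cation is long-lived and may lose H5 reversibly to the indene. That would erase C5 and with it the ring fusion before hydride is delivered. The fallback replaces the cation by a radical and runs from 30 to 31. Alcohol 30 is acylated on both hydroxyl groups (KN(SiMe3)2, then methyl chlorooxoacetate) to the bis(methyl oxalate) F6. Reduction with Bu3SnH and AIBN in toluene at 110 °C cleaves the tertiary C1–O bond, and the benzylic radical takes hydrogen from the face opposite to ring C to give aryl oxalate F7. K2CO3 in methanol removes the aryl oxalate and gives 31.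

**Step 17.** Release of the quinone methide from the free benzhydrol may be slow under base, so that the ylide is consumed by self-coupling; facial selectivity at C4 is argued from models only. The fallback pre-activates the benzhydrol and runs from 32 to 36. Compound 32 is converted with sodium 4-methylbenzenesulfinate and acetic acid into the 2-(arylsulfonylalkyl)phenol F8, which eliminates sulfinate with Cs2CO3 at 25 °C in the presence of 33 and gives 36 through the same quinone methide 35.

**Step 18.** The benzylic C6–O bond may ionise and the furan open or rearrange while eight ethers are being cleaved by a strong Lewis acid. The fallback changes the bond-breaking mode from electrophilic to nucleophilic and runs from 36 to 37. NaSEt in DMF at 130 to 150 °C removes the methyl groups by SN2 attack at carbon under basic conditions, where the furan cannot ionise; no new compound is involved.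

## Further compounds

F1 | step 9 | 1,2-dibromo-3,5-dimethoxybenzene | COc1cc(OC)c(Br)c(Br)c1
F2 | step 9 | methyl 2-(2-bromo-3,5-dimethoxyphenyl)-3-(3,5-dimethoxyphenyl)-5,7-dimethoxy-4-(4-methoxyphenyl)-1-oxo-1,2,3,4-tetrahydronaphthalene-2-carboxylate (new aryl group trans to ring A; C3 and C4 of the tetralone as in 19) | COc1cc(OC)cc(c1)[C@H]1[C@H](c2ccc(OC)cc2)c2c(OC)cc(OC)cc2C(=O)[C@]1(C(=O)OC)c1cc(OC)cc(OC)c1Br
F3 | step 7 | [3,5-dimethoxy-2-(4-methoxybenzyl)phenyl]methanol | COc1ccc(Cc2c(CO)cc(OC)cc2OC)cc1
F4 | step 7 | 3,5-dimethoxy-2-(4-methoxybenzyl)benzaldehyde | COc1ccc(Cc2c(C=O)cc(OC)cc2OC)cc1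
F5 | step 7 | racemic methyl 3-(3,5-dimethoxyphenyl)-1-hydroxy-5,7-dimethoxy-4-(4-methoxyphenyl)-1,2,3,4-tetrahydronaphthalene-2-carboxylate (OH cis to the ester; aryl groups as in 18; one enantiomer drawn) | COc1cc(OC)cc(c1)[C@H]1[C@H](c2ccc(OC)cc2)c2c(OC)cc(OC)cc2[C@H](O)[C@@H]1C(=O)OC
F6 | step 14 | bis(methyl oxalate) of 30 (on the C1 oxygen and on the c2 phenol) | COc1ccc([C@@]2(OC(=O)C(=O)OC)c3c(OC)cc(OC)cc3[C@H]3[C@H](c4ccc(OC)cc4)c4c(OC)cc(OC)cc4C(=O)c4c(OC(=O)C(=O)OC)cc(OC)cc4[C@H]23)cc1
F7 | step 14 | aryl methyl oxalate of 31 (on the c2 phenol) | COc1ccc([C@@H]2c3c(OC)cc(OC)cc3[C@H]3[C@H](c4ccc(OC)cc4)c4c(OC)cc(OC)cc4C(=O)c4c(OC(=O)C(=O)OC)cc(OC)cc4[C@H]23)cc1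
F8 | step 17 | 4-methylphenyl sulfone at C4 derived from 32 (both C4 epimers; c2 phenol) | COc1ccc([C@@H]2c3c(OC)cc(OC)cc3[C@H]3[C@H](c4ccc(OC)cc4)c4c(OC)cc(OC)cc4C(S(=O)(=O)c5ccc(C)cc5)c4c(O)cc(OC)cc4[C@H]23)cc1
F0 | step 18 | none | none
A1 | alternative 1 | indane with ring A as a 4-hydroxy-6-ethoxy resorcinol derivative (product of the benzannulation) | COc1ccc([C@@H]2c3c(O)cc(OCC)cc3[C@@H](CO[Si](C)(C)C(C)(C)C)[C@@H]2c2cc(OC)cc(OC)c2)cc1
A2 | alternative 1 | cyclopentenyl diazomethyl ketone | COc1ccc([C@@H]2C=C(C(=O)C=[N+]=[N-])[C@@H](CO[Si](C)(C)C(C)(C)C)[C@@H]2c2cc(OC)cc(OC)c2)cc1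
A3 | alternative 1 | ethoxyacetylene | CCOC#C
A4 | alternative 2 | 1,2-cis-2,3-trans indane with C3 as the dimethyl acetal (product of the ring contraction) | COc1ccc([C@@H]2c3c(OC)cc(OC)cc3[C@@H](C(OC)OC)[C@@H]2c2cc(OC)cc(OC)c2)cc1
A5 | alternative 2 | cis-1,2-diaryl-1,2-dihydronaphthalene | COc1ccc([C@@H]2c3c(OC)cc(OC)cc3C=C[C@@H]2c2cc(OC)cc(OC)c2)cc1
A6 | alternative 3 | hexacyclic ketone with the C1 carbonyl and the eight-membered ring closed (product of the enolate arylation) | O=C2c3c(OC)cc(OC)cc3[C@H]3[C@H](c4ccc(OC)cc4)c4c(OC)cc(OC)cc4[C@@H]4c5c(cc(OC)cc5[C@H]23)O[C@H]4c2ccc(OC)cc2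
A7 | alternative 3 | indan-1-one tethered through C3 and ring B to the bromo dihydrobenzofuran | O=C2c3c(OC)cc(OC)cc3[C@@H]([C@H](c4ccc(OC)cc4)c4c(OC)cc(OC)cc4[C@@H]4c5c(cc(OC)cc5Br)O[C@H]4c4ccc(OC)cc4)C2
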